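**Retrosynthetic overview**

1. Pervilleanone ⇐ fluoride cleavage of a bis(isoflavanone) in which two protected target molecules are joined through their 7-oxygens by one di-tert-butylsilylene.
2. Key disconnection: the C2–C3 bond of each pyranone ring ⇐ enantioselective dirhodium-carbenoid 1,6 C–H insertion of an aryl(aroyl)diazomethane carbon into the ortho O–CH3 group of ring A. Run two-fold, it closes both pyranone rings and sets both C3 centres in one operation.
3. Bis(diazo ketone) ⇐ diazo transfer ⇐ bis(deoxybenzoin) ⇐ two-fold Pd α-arylation of a silylene-linked bis(2-methoxyacetophenone) with the ring B aryl bromide.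
4. Ring B bromide ⇐ 2,3-dimethoxyphenol by para-bromination, γ-selective prenyl cross-coupling (gives the 1,1-dimethylallyl group), ortho-bromination and O-silylation.
5. Ring order: rings A and B come as benzene rings from the starting materials; the pyranone ring (ring C) is the only ring made, formed last, both copies together.

Assumption: the absolute sense of induction of the new C–H insertion is taken to be (3R) with Rh2(S-PTTL)4 (dirhodium tetrakis[N-phthaloyl-(S)-tert-leucinate]); if the first run shows the opposite sense, the mirror-image catalyst Rh2(R-PTTL)4 is used and nothing else changes.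

**Route**

Step 1
Reactants: 1 2,3-dimethoxyphenol; 2 N-bromosuccinimide
Product: 3 4-bromo-2,3-dimethoxyphenol
Conditions: NBS (1.0 equiv), MeCN, −20 → 0 °C
Reagents that add atoms: N-bromosuccinimide, O=C1CCC(=O)N1Br
Why: Electrophilic aromatic bromination (SEAr) of the free phenol goes para to the hydroxyl group, the most activated position, which is also ortho to a methoxy group.

Step 2
Reactants: 3 4-bromo-2,3-dimethoxyphenol; 4 4,4,5,5-tetramethyl-2-(3-methylbut-2-en-1-yl)-1,3,2-dioxaborolane (prenylB(pin))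
Product: 5 2,3-dimethoxy-4-(2-methylbut-3-en-2-yl)phenol
Conditions: 4 (1.5 equiv), Pd(OAc)2 (2 mol %), γ-selective dialkylbiarylphosphine ligand (4 mol %), K3PO4 (aq, 3 equiv), THF, 40 °C
Reagents that add atoms: prenylB(pin), CC(C)=CCB1OC(C)(C)C(C)(C)O1
Why: Ligand-controlled γ-selective allyl–aryl Suzuki–Miyaura coupling, in which SE2′ transmetalation puts palladium on the tertiary allyl carbon and reductive elimination occurs there before σ–π–σ isomerisation, installs the 1,1-dimethylallyl group with its quaternary benzylic carbon in one step.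

Step 3
Reactants: 5 2,3-dimethoxy-4-(2-methylbut-3-en-2-yl)phenol; 2 N-bromosuccinimide
Product: 6 6-bromo-2,3-dimethoxy-4-(2-methylbut-3-en-2-yl)phenol
Conditions: NBS (1.0 equiv), i-Pr2NH (10 mol %), CH2Cl2, −78 → 0 °C
Reagents that add atoms: N-bromosuccinimide, O=C1CCC(=O)N1Br
Why: Amine-mediated ortho-selective SEAr bromination of the phenol at its only free ortho/para position (para is blocked by the tert-alkyl group) is fast enough at low temperature that the vinyl group, which has no allylic hydrogen, is not touched.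

Step 4
Reactants: 6 6-bromo-2,3-dimethoxy-4-(2-methylbut-3-en-2-yl)phenol; 7 tert-butyl(chloro)dimethylsilane
Product: 8 [6-bromo-2,3-dimethoxy-4-(2-methylbut-3-en-2-yl)phenoxy](tert-butyl)dimethylsilane
Conditions: TBSCl (1.3 equiv), imidazole (2.5 equiv), DMAP (cat.), DMF, 40 °C
Reagents that add atoms: tert-butyl(chloro)dimethylsilane, CC(C)(C)[Si](C)(C)Cl
Why: Standard O-silylation masks the phenol with a group that has no C–H bond on the atom next to oxygen, so it cannot undergo 1,5 C–H insertion in step 8, and that later leaves with fluoride.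

Step 5
Reactants: 9 1-(4-hydroxy-2-methoxyphenyl)ethanone (2 equiv); 10 di-tert-butylsilanediyl bis(trifluoromethanesulfonate)
Product: 12 bis(4-acetyl-3-methoxyphenoxy)di-tert-butylsilane, via silyl triflate 11 (not isolated)
Conditions: 10 (0.5 equiv relative to 9), imidazole (2.5 equiv), DMF, 0 → 50 °C
Reagents that add atoms: di-tert-butylsilanediyl bis(trifluoromethanesulfonate), CC(C)(C)[Si](OS(=O)(=O)C(F)(F)F)(OS(=O)(=O)C(F)(F)F)C(C)(C)C
Why: Two successive nucleophilic substitutions at silicon by the acidic para-acyl phenol join two ketone units through one di-tert-butylsilylene, which protects both phenols and makes every later operation two-directional.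

Step 6
Reactants: 12 bis(4-acetyl-3-methoxyphenoxy)di-tert-butylsilane; 8 [6-bromo-2,3-dimethoxy-4-(2-methylbut-3-en-2-yl)phenoxy](tert-butyl)dimethylsilane (2.3 equiv)
Product: 14 di-tert-butylbis(4-{[2-{[tert-butyl(dimethyl)silyl]oxy}-3,4-dimethoxy-5-(2-methylbut-3-en-2-yl)phenyl]acetyl}-3-methoxyphenoxy)silane (bis-deoxybenzoin), via mono-arylated ketone 13 (not isolated)
Conditions: Pd2(dba)3 (2.5 mol %), XPhos (6 mol %), K3PO4 (6 equiv), toluene, 90 °C
Reagents that add atoms: none
Why: Palladium-catalysed ketone α-arylation (Buchwald–Hartwig type) of each methyl ketone enolate with the aryl bromide is run with K3PO4 so that the aryl silyl ethers survive, and the ortho silyloxy group of the new benzylic aryl suppresses a second arylation.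

Step 7
Reactants: 14 bis-deoxybenzoin; 15 4-acetamidobenzenesulfonyl azide (p-ABSA)
Product: 17 di-tert-butylbis(4-{diazo[2-{[tert-butyl(dimethyl)silyl]oxy}-3,4-dimethoxy-5-(2-methylbut-3-en-2-yl)phenyl]acetyl}-3-methoxyphenoxy)silane (bis-diazo ketone), via mono-diazo ketone 16 (not isolated)
Conditions: p-ABSA (2.6 equiv), DBU (3 equiv), dry MeCN, 0 °C → rt
Reagents that add atoms: 4-acetamidobenzenesulfonyl azide, CC(=O)Nc1ccc(cc1)S(=O)(=O)N=[N+]=[N-]
Why: Regitz diazo transfer, in which DBU deprotonates each doubly activated benzylic methylene and the enolate takes N2 from the sulfonyl azide, gives the two aryl(aroyl)diazomethane units.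

Step 8
Reactants: 17 bis-diazo ketone
Product: 19 di-tert-butylbis({(3R)-3-[2-{[tert-butyl(dimethyl)silyl]oxy}-3,4-dimethoxy-5-(2-methylbut-3-en-2-yl)phenyl]-4-oxo-3,4-dihydro-2H-chromen-7-yl}oxy)silane (3R,3′R), via mono-cyclised diazo ketone 18 (not isolated)
Conditions: Rh2(S-PTTL)4 (2 mol %), PhCF3, slow addition of 17 over 4 h at 0 °C, then rt
Reagents that add atoms: none
Why: Proposed new method: each diazo ketone gives a donor/acceptor rhodium carbenoid (aryl donor, aroyl acceptor) whose carbon inserts into a C–H bond of the ortho methoxy group of the aroyl ring, a 1,6 insertion through a six-membered transition state helped by the oxygen lone pair and by the absence of any 1,5 C–H bond or other heteroatom-activated C–H within reach, so the former O-methyl carbon becomes C2 and both pyranone rings close in the same operation, while the chiral carboxylate pocket decides which face of the carbenoid carbon bonds and sets C3 as (R) in each half under neutral conditions that do not enolise the new α-aryl ketone; the closest known reactions are the dirhodium-catalysed enantioselective intramolecular C–H insertions of α-aryl-α-diazo ketones to 2-arylcyclopentanones and of ortho-alkoxyaryl diazo ketones to chromanones.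

Step 9
Reactants: 19 silylene-linked bis(isoflavanone)
Product: 22 pervilleanone (2 equiv), via fluorosilyl ether 20 (not isolated), via 2′-O-silyl phenol 21 (not isolated)
Conditions: HF·pyridine (excess), pyridine, THF, 0 °C → rt
Reagents that add atoms: none
Why: Fluoride-driven cleavage of the four aryl O–Si bonds (Si–F bond formation is the driving force) in pyridine-buffered HF is too weakly acidic and too non-basic to enolise the α-aryl ketone or cyclodehydrate the 2′-hydroxy ketone, so C3 stays (R) and each molecule of 19 releases two molecules of the target.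

**Compound list**

1 | 2,3-dimethoxyphenol | COc1cccc(O)c1OC | starting material
2 | N-bromosuccinimide | O=C1CCC(=O)N1Br | starting material
3 | 4-bromo-2,3-dimethoxyphenol | COc1c(O)ccc(Br)c1OC | intermediate
4 | 4,4,5,5-tetramethyl-2-(3-methylbut-2-en-1-yl)-1,3,2-dioxaborolane | CC(C)=CCB1OC(C)(C)C(C)(C)O1 | starting material
5 | 2,3-dimethoxy-4-(2-methylbut-3-en-2-yl)phenol | C=CC(C)(C)c1ccc(O)c(OC)c1OC | intermediate
6 | 6-bromo-2,3-dimethoxy-4-(2-methylbut-3-en-2-yl)phenol | C=CC(C)(C)c1cc(Br)c(O)c(OC)c1OC | intermediate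
7 | tert-butyl(chloro)dimethylsilane | CC(C)(C)[Si](C)(C)Cl | starting material
8 | [6-bromo-2,3-dimethoxy-4-(2-methylbut-3-en-2-yl)phenoxy](tert-butyl)dimethylsilane | C=CC(C)(C)c1cc(Br)c(O[Si](C)(C)C(C)(C)C)c(OC)c1OC | intermediate
9 | 1-(4-hydroxy-2-methoxyphenyl)ethanone | CC(=O)c1ccc(O)cc1OC | starting material
10 | di-tert-butylsilanediyl bis(trifluoromethanesulfonate) | CC(C)(C)[Si](OS(=O)(=O)C(F)(F)F)(OS(=O)(=O)C(F)(F)F)C(C)(C)C | starting material
11 | 1-[4-({di-tert-butyl[(trifluoromethanesulfonyl)oxy]silyl}oxy)-2-methoxyphenyl]ethanone | CC(=O)c1ccc(O[Si](OS(=O)(=O)C(F)(F)F)(C(C)(C)C)C(C)(C)C)cc1OC | intermediate (not isolated)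
12 | bis(4-acetyl-3-methoxyphenoxy)di-tert-butylsilane | CC(=O)c1ccc(O[Si](C(C)(C)C)(C(C)(C)C)Oc2ccc(C(C)=O)c(OC)c2)cc1OC | intermediate
13 | (4-acetyl-3-methoxyphenoxy)(4-{[2-{[tert-butyl(dimethyl)silyl]oxy}-3,4-dimethoxy-5-(2-methylbut-3-en-2-yl)phenyl]acetyl}-3-methoxyphenoxy)di-tert-butylsilane | C=CC(C)(C)c1cc(CC(=O)c2ccc(O[Si](C(C)(C)C)(C(C)(C)C)Oc3ccc(C(C)=O)c(OC)c3)cc2OC)c(O[Si](C)(C)C(C)(C)C)c(OC)c1OC | intermediate (not isolated)
14 | di-tert-butylbis(4-{[2-{[tert-butyl(dimethyl)silyl]oxy}-3,4-dimethoxy-5-(2-methylbut-3-en-2-yl)phenyl]acetyl}-3-methoxyphenoxy)silane | C=CC(C)(C)c1cc(CC(=O)c2ccc(O[Si](C(C)(C)C)(C(C)(C)C)Oc3ccc(C(=O)Cc4cc(C(C)(C)C=C)c(OC)c(OC)c4O[Si](C)(C)C(C)(C)C)c(OC)c3)cc2OC)c(O[Si](C)(C)C(C)(C)C)c(OC)c1OC | intermediate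
15 | 4-acetamidobenzenesulfonyl azide | CC(=O)Nc1ccc(cc1)S(=O)(=O)N=[N+]=[N-] | starting material
16 | mono-diazo ketone: as 14, but one arm carries C(=N2) between the carbonyl group and ring B | C=CC(C)(C)c1cc(C(=[N+]=[N-])C(=O)c2ccc(O[Si](C(C)(C)C)(C(C)(C)C)Oc3ccc(C(=O)Cc4cc(C(C)(C)C=C)c(OC)c(OC)c4O[Si](C)(C)C(C)(C)C)c(OC)c3)cc2OC)c(O[Si](C)(C)C(C)(C)C)c(OC)c1OC | intermediate (not isolated)
17 | di-tert-butylbis(4-{diazo[2-{[tert-butyl(dimethyl)silyl]oxy}-3,4-dimethoxy-5-(2-methylbut-3-en-2-yl)phenyl]acetyl}-3-methoxyphenoxy)silane | C=CC(C)(C)c1cc(C(=[N+]=[N-])C(=O)c2ccc(O[Si](C(C)(C)C)(C(C)(C)C)Oc3ccc(C(=O)C(=[N+]=[N-])c4cc(C(C)(C)C=C)c(OC)c(OC)c4O[Si](C)(C)C(C)(C)C)c(OC)c3)cc2OC)c(O[Si](C)(C)C(C)(C)C)c(OC)c1OC | intermediate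
18 | mono-cyclised diazo ketone: one (3R)-chromanone arm as in 19, one diazo ketone arm as in 17 | C=CC(C)(C)c1cc([C@@H]2COc3cc(O[Si](C(C)(C)C)(C(C)(C)C)Oc4ccc(C(=O)C(=[N+]=[N-])c5cc(C(C)(C)C=C)c(OC)c(OC)c5O[Si](C)(C)C(C)(C)C)c(OC)c4)ccc3C2=O)c(O[Si](C)(C)C(C)(C)C)c(OC)c1OC | intermediate (not isolated)
19 | di-tert-butylbis({(3R)-3-[2-{[tert-butyl(dimethyl)silyl]oxy}-3,4-dimethoxy-5-(2-methylbut-3-en-2-yl)phenyl]-4-oxo-3,4-dihydro-2H-chromen-7-yl}oxy)silane | C=CC(C)(C)c1cc([C@@H]2COc3cc(O[Si](C(C)(C)C)(C(C)(C)C)Oc4ccc5c(c4)OC[C@@H](c6cc(C(C)(C)C=C)c(OC)c(OC)c6O[Si](C)(C)C(C)(C)C)C5=O)ccc3C2=O)c(O[Si](C)(C)C(C)(C)C)c(OC)c1OC | intermediate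
20 | (3R)-3-[2-{[tert-butyl(dimethyl)silyl]oxy}-3,4-dimethoxy-5-(2-methylbut-3-en-2-yl)phenyl]-7-{[di-tert-butyl(fluoro)silyl]oxy}-2,3-dihydro-4H-chromen-4-one | C=CC(C)(C)c1cc([C@@H]2COc3cc(O[Si](F)(C(C)(C)C)C(C)(C)C)ccc3C2=O)c(O[Si](C)(C)C(C)(C)C)c(OC)c1OC | intermediate (not isolated)
21 | (3R)-3-[2-{[tert-butyl(dimethyl)silyl]oxy}-3,4-dimethoxy-5-(2-methylbut-3-en-2-yl)phenyl]-7-hydroxy-2,3-dihydro-4H-chromen-4-one | C=CC(C)(C)c1cc([C@@H]2COc3cc(O)ccc3C2=O)c(O[Si](C)(C)C(C)(C)C)c(OC)c1OC | intermediate (not isolated)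
22 | pervilleanone, (3R)-7-hydroxy-3-[2-hydroxy-3,4-dimethoxy-5-(2-methylbut-3-en-2-yl)phenyl]-2,3-dihydro-4H-chromen-4-one | C=CC(C)(C)c1cc([C@@H]2COc3cc(O)ccc3C2=O)c(O)c(OC)c1OC | target

**Step count and risks**

Total step count: 9. Longest linear sequence: 8 steps (1 → 3 → 5 → 6 → 8 → 14 → 17 → 19 → 22); step 5 is the one-step side branch.

The three steps most likely to fail are steps 2, 6 and 8; step 8 carries the most risk.

Step 2 (γ-selective prenyl coupling). The ortho-methoxy bromophenol may give the linear prenyl arene or mixtures instead of the quaternary 1,1-dimethylallyl product. The fallback sets out from 3 and comes back at 5, building the quaternary carbon by carbonyl chemistry instead of allyl coupling. Compound 3 is silylated with chlorotri(propan-2-yl)silane and imidazole to (4-bromo-2,3-dimethoxyphenoxy)tri(propan-2-yl)silane F1. Palladium-catalysed α-arylation of 2-methylpropanal with F1 (Pd(OAc)2, rac-BINAP, Cs2CO3, dioxane, 80 °C) gives 2-(2,3-dimethoxy-4-{[tri(propan-2-yl)silyl]oxy}phenyl)-2-methylpropanal F2. Wittig methylenation (Ph3P=CH2 from the phosphonium bromide and KOt-Bu, THF) gives [2,3-dimethoxy-4-(2-methylbut-3-en-2-yl)phenoxy]tri(propan-2-yl)silane F3, and Bu4NF frees 5.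

Step 6 (two-fold α-arylation). The hindered ortho-silyloxy bromide may couple sluggishly, and the silylene may not survive long heating with base. The fallback sets out from 12 (and, for the aryl partner, from 5) and comes back at 17, so steps 6 and 7 are both bypassed: the diazo group is installed first and the diazo carbon is arylated afterwards. Both methyl ketones of 12 are trifluoroacetylated (LiN(SiMe3)2, CF3CO2CH2CF3, THF, −78 °C) to di-tert-butylbis[3-methoxy-4-(4,4,4-trifluoro-3-oxobutanoyl)phenoxy]silane F4. Detrifluoroacetylative diazo transfer with 15 (Et3N, H2O, MeCN) gives di-tert-butylbis[4-(diazoacetyl)-3-methoxyphenoxy]silane F5. Separately, 5 is iodinated ortho to the hydroxyl group (N-iodosuccinimide, cat. i-Pr2NH, CH2Cl2) to 6-iodo-2,3-dimethoxy-4-(2-methylbut-3-en-2-yl)phenol F6, which is silylated with 7 to tert-butyl[6-iodo-2,3-dimethoxy-4-(2-methylbut-3-en-2-yl)phenoxy]dimethylsilane F7. Palladium-catalysed C–H arylation of the acyl diazomethane units of F5 with F7 (Pd(PPh3)4, Ag2CO3, Et3N, toluene, rt) then gives 17.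

Step 8 (two-fold C–H insertion). Possible failures are oxonium ylide formation at the methoxy oxygen followed by a 1,2-methyl shift to a 2-methylbenzofuran-3-one, Wolff rearrangement, carbenoid attack on a vinyl group, and low enantioselectivity on this new substrate class. One point in favour of the linked design: the minor-enantiomer units collect mostly in the heterochiral (3R,3′S) diastereomer of 19, so if that diastereomer can be removed (crystallisation or HPLC) before step 9, the ee of 22 rises above the per-site selectivity. The stereocentres are far apart, so this separation is not assured.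

The fallback sets out from 8 and comes back at 22 (through 21). It forms the C3–aryl bond on a bought pyranone ring and sets C3 by catalytic enantioselective protonation.
- Commercial 7-hydroxy-2,3-dihydro-4H-chromen-4-one is silylated with 7 to 7-{[tert-butyl(dimethyl)silyl]oxy}-2,3-dihydro-4H-chromen-4-one F8.
- Palladium-catalysed α-arylation with 8 (Pd2(dba)3, XPhos, K3PO4, toluene, 90 °C) gives racemic 7-{[tert-butyl(dimethyl)silyl]oxy}-3-[2-{[tert-butyl(dimethyl)silyl]oxy}-3,4-dimethoxy-5-(2-methylbut-3-en-2-yl)phenyl]-2,3-dihydro-4H-chromen-4-one F9.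
- KN(SiMe3)2 and allyl chloroformate (THF, −78 °C) give the enol carbonate prop-2-en-1-yl 7-{[tert-butyl(dimethyl)silyl]oxy}-3-[2-{[tert-butyl(dimethyl)silyl]oxy}-3,4-dimethoxy-5-(2-methylbut-3-en-2-yl)phenyl]-2H-chromen-4-yl carbonate F10.
- Decarboxylative enantioselective protonation (Pd2(dba)3, t-Bu-PHOX in the antipode that gives 3R, Meldrum's acid, dioxane, 40 °C; zerovalent palladium ionises the allyl carbonate and the chiral palladium enolate is protonated) gives the (3R)-bis-silyl isoflavanone F11.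
- Pyridine-buffered HF·pyridine converts F11 into 22 by way of 21.

**Further compounds**

F1 | step 2 | (4-bromo-2,3-dimethoxyphenoxy)tri(propan-2-yl)silane | COc1c(O[Si](C(C)C)(C(C)C)C(C)C)ccc(Br)c1OC
F2 | step 2 | 2-(2,3-dimethoxy-4-{[tri(propan-2-yl)silyl]oxy}phenyl)-2-methylpropanal | CC(C)(C=O)c1ccc(O[Si](C(C)C)(C(C)C)C(C)C)c(OC)c1OC
F3 | step 2 | [2,3-dimethoxy-4-(2-methylbut-3-en-2-yl)phenoxy]tri(propan-2-yl)silane | C=CC(C)(C)c1ccc(O[Si](C(C)C)(C(C)C)C(C)C)c(OC)c1OC
F4 | step 6 | di-tert-butylbis[3-methoxy-4-(4,4,4-trifluoro-3-oxobutanoyl)phenoxy]silane | COc1cc(O[Si](C(C)(C)C)(C(C)(C)C)Oc2ccc(C(=O)CC(=O)C(F)(F)F)c(OC)c2)ccc1C(=O)CC(=O)C(F)(F)F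
F5 | step 6 | di-tert-butylbis[4-(diazoacetyl)-3-methoxyphenoxy]silane | COc1cc(O[Si](C(C)(C)C)(C(C)(C)C)Oc2ccc(C(=O)C=[N+]=[N-])c(OC)c2)ccc1C(=O)C=[N+]=[N-]
F6 | step 6 | 6-iodo-2,3-dimethoxy-4-(2-methylbut-3-en-2-yl)phenol | C=CC(C)(C)c1cc(I)c(O)c(OC)c1OC
F7 | step 6 | tert-butyl[6-iodo-2,3-dimethoxy-4-(2-methylbut-3-en-2-yl)phenoxy]dimethylsilane | C=CC(C)(C)c1cc(I)c(O[Si](C)(C)C(C)(C)C)c(OC)c1OC
F8 | step 8 | 7-{[tert-butyl(dimethyl)silyl]oxy}-2,3-dihydro-4H-chromen-4-one | CC(C)(C)[Si](C)(C)Oc1ccc2C(=O)CCOc2c1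
F9 | step 8 | racemic 7-{[tert-butyl(dimethyl)silyl]oxy}-3-[2-{[tert-butyl(dimethyl)silyl]oxy}-3,4-dimethoxy-5-(2-methylbut-3-en-2-yl)phenyl]-2,3-dihydro-4H-chromen-4-one | C=CC(C)(C)c1cc(C2COc3cc(O[Si](C)(C)C(C)(C)C)ccc3C2=O)c(O[Si](C)(C)C(C)(C)C)c(OC)c1OC
F10 | step 8 | prop-2-en-1-yl 7-{[tert-butyl(dimethyl)silyl]oxy}-3-[2-{[tert-butyl(dimethyl)silyl]oxy}-3,4-dimethoxy-5-(2-methylbut-3-en-2-yl)phenyl]-2H-chromen-4-yl carbonate | C=CCOC(=O)OC1=C(c2cc(C(C)(C)C=C)c(OC)c(OC)c2O[Si](C)(C)C(C)(C)C)COc2cc(O[Si](C)(C)C(C)(C)C)ccc12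
F11 | step 8 | (3R)-7-{[tert-butyl(dimethyl)silyl]oxy}-3-[2-{[tert-butyl(dimethyl)silyl]oxy}-3,4-dimethoxy-5-(2-methylbut-3-en-2-yl)phenyl]-2,3-dihydro-4H-chromen-4-one | C=CC(C)(C)c1cc([C@@H]2COc3cc(O[Si](C)(C)C(C)(C)C)ccc3C2=O)c(O[Si](C)(C)C(C)(C)C)c(OC)c1OC
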